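**Retrosynthetic overview**
- The target is a 6,8''-biflavone: an acacetin unit (unprimed) joined through C6 to C8'' of an apigenin unit (double-primed, its ring B triple-primed). The strategy rests on ring A of the apigenin half, a phloroglucinol ring in which C8'' lies between the oxygen on C7'' and the ring oxygen on C8a'' and carries the C6 aryl group, so that the C6–C8'' axis has four ortho oxygens.
- Key disconnection: ring A of the apigenin half is opened at C8''–C8a'', C7''–C6'' and C8a''–C4a''. In the forward sense a C6 (silyloxy)ethynyl group on the acacetin half and 3-ethoxycyclobutenone are joined in a Danheiser benzannulation; the C6–C8'' bond is already present as the aryl–alkyne bond.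
- The alkyne precursor comes from acacetin: O7 isopropylation, C6 iodination beside the free 5-OH, O5 methylation, Sonogashira coupling, C-desilylation, then oxygenation and O-silylation of the acetylide.
- Ring C of the apigenin half follows: C-acetylation at C4a'' ortho to the free 8a''-OH, aroyl transfer from 4-isopropoxybenzoyl chloride, cyclodehydration (O1''–C2''), then fluoride and BCl3.
- Ring order: the three acacetin rings are bought in; ring A of the apigenin half forms in step 7, its pyranone ring C in step 11, and its ring B arrives with the aroyl chloride.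

Key step: step 7

Remark: the target SMILES carries no descriptor for the C6–C8'' axis, so the biaryl is made as the racemate; acacetin, 3-ethoxycyclobut-2-en-1-one and 4-isopropoxybenzoic acid are taken as purchased.

**Route**

Step 1
Reactants: 1 acacetin (5,7-dihydroxy-4'-methoxyflavone)
Product: 2 5-hydroxy-7-isopropoxy-4'-methoxyflavone
Conditions: 2-bromopropane (1.3 equiv), K2CO3, DMF, 50 °C
Reagents that add atoms: 2-bromopropane, CC(C)Br
Why: Williamson alkylation should take place at O7 only, because the 7-OH is the acidic, unchelated phenol whereas the 5-OH is held in a hydrogen bond to the C4 carbonyl.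

Step 2
Reactants: 2 5-hydroxy-7-isopropoxy-4'-methoxyflavone
Product: 3 5-hydroxy-6-iodo-7-isopropoxy-4'-methoxyflavone
Conditions: BnNMe3 ICl2 (1.1 equiv), CaCO3, CH2Cl2–MeOH, rt
Reagents that add atoms: benzyltrimethylammonium dichloroiodate, C[N+](C)(C)Cc1ccccc1.Cl[I-]Cl
Why: Electrophilic aromatic iodination of a 5-hydroxy-7-alkoxyflavone with the buffered dichloroiodate is expected at C6, ortho to the free phenol, rather than at C8, and the enone-deactivated anisole ring B should stay untouched.

Step 3
Reactants: 3 5-hydroxy-6-iodo-7-isopropoxy-4'-methoxyflavone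
Product: 4 6-iodo-7-isopropoxy-5,4'-dimethoxyflavone
Conditions: Me2SO4, K2CO3, acetone, reflux
Reagents that add atoms: dimethyl sulfate, COS(=O)(=O)OC
Why: Williamson methylation with a small, reactive electrophile is the reliable way to cap the chelated, iodine-flanked 5-OH; methyl keeps the flank of C6 small and is removable at the end by chelation-assisted cleavage beside C4=O, which the 4'-methyl ether cannot undergo.

Step 4
Reactants: 4 6-iodo-7-isopropoxy-5,4'-dimethoxyflavone; 5 ethynyltrimethylsilane
Product: 6 7-isopropoxy-5,4'-dimethoxy-6-[(trimethylsilyl)ethynyl]flavone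
Conditions: PdCl2(PPh3)2 (cat.), CuI (cat.), Et3N, DMF, 70 °C
Reagents that add atoms: none
Why: Sonogashira coupling should succeed because an aryl iodide adds oxidatively to zerovalent palladium even between two ortho alkoxy groups and the linear alkyne is undemanding sterically.

Step 5
Reactants: 6 7-isopropoxy-5,4'-dimethoxy-6-[(trimethylsilyl)ethynyl]flavone
Product: 7 6-ethynyl-7-isopropoxy-5,4'-dimethoxyflavone
Conditions: K2CO3 (cat.), MeOH–THF, rt
Reagents that add atoms: none
Why: Carbonate-catalysed methanolysis of the C(sp)–SiMe3 bond is fast at room temperature and leaves the pyranone and the aryl ethers alone.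

Step 6
Reactants: 7 6-ethynyl-7-isopropoxy-5,4'-dimethoxyflavone
Product: 10 7-isopropoxy-5,4'-dimethoxy-6-[(triisopropylsilyloxy)ethynyl]flavone, via lithium acetylide 8 (not isolated), via lithium ynolate 9 (not isolated)
Conditions: LiN(SiMe3)2 (1.05 equiv), THF, −78 °C; t-BuOOLi (from t-BuOOH and LiN(SiMe3)2, THF, −78 °C), −78 → 0 °C; i-Pr3SiOTf, −78 → 0 °C
Reagents that add atoms: tert-butyl hydroperoxide, CC(C)(C)OO; triisopropylsilyl trifluoromethanesulfonate, CC(C)[Si](OS(=O)(=O)C(F)(F)F)(C(C)C)C(C)C
Why: Electrophilic oxygenation of a lithium acetylide by lithium tert-butyl peroxide gives the ynolate, which the bulky silyl triflate should trap on oxygen; the alkyne C–H is by far the most acidic site, so the amide base should not touch C3–H at −78 °C, and the vinylogous-ester C2=C3 bond is a poor acceptor for the peroxide.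

Step 7
Reactants: 10 7-isopropoxy-5,4'-dimethoxy-6-[(triisopropylsilyloxy)ethynyl]flavone; 11 3-ethoxycyclobut-2-en-1-one
Product: 16 6-[4-ethoxy-2-hydroxy-6-(triisopropylsilyloxy)phenyl]-7-isopropoxy-5,4'-dimethoxyflavone, via vinylketene 12 (not isolated), via vinylcyclobutenone 13 (not isolated), via dienylketene 14 (not isolated), via cyclohexadienone 15 (not isolated)
Conditions: 11 (2 equiv), toluene, sealed tube, 80 °C then 110 °C
Reagents that add atoms: none
Why: Heating should open 11 by a 4π electrocyclic reaction to (1-ethoxyvinyl)ketene 12, whose ketene C=C adds [2+2] to the siloxyalkyne to give 13 (forming C8''–C8a'' and C7''–C6''); a second 4π opening gives dienylketene 14. The closest known reaction type is the Danheiser benzannulation of cyclobutenones with trialkylsilyloxyalkynes; the alkoxy group on the cyclobutenone and the ortho-flanked aryl group on the alkyne are the less explored features. The new six-membered carbocycle closes by thermal 6π electrocyclization of 14 (forming C8a''–C4a'') to cyclohexadienone 15, which tautomerizes to the phenol. No stereocentre is created; C4 of 13 is transient and the biaryl axis is formed as a racemate. The step needs one regiochemistry in the [2+2], and the silyloxy group secures it: oxygen donation makes the aryl-bearing alkyne carbon the nucleophile, so it bonds to the ketene carbonyl carbon and the product carries free OH on C8a'', silyl ether on C7'' and ethyl ether on C5''. The congested tetra-ortho-oxygenated axis is never made by a coupling, since C6–C8'' is already in place in 10.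

Step 8
Reactants: 16 6-[4-ethoxy-2-hydroxy-6-(triisopropylsilyloxy)phenyl]-7-isopropoxy-5,4'-dimethoxyflavone
Product: 18 6-[3-acetyl-4-ethoxy-2-hydroxy-6-(triisopropylsilyloxy)phenyl]-7-isopropoxy-5,4'-dimethoxyflavone, via difluoroboron chelate 17 (not isolated)
Conditions: Ac2O (1.5 equiv), BF3·OEt2 (5 equiv), CH2Cl2, 0 → 40 °C; then NaOAc, MeOH–H2O, 50 °C
Reagents that add atoms: acetic anhydride, CC(=O)OC(C)=O
Why: Friedel–Crafts acetylation in the Fries manifold should go ortho to the free phenol at C4a'', because boron ties O8a'' and the new carbonyl into a six-membered chelate while C6'' is shielded by the silyl ether and the ethoxy group; acetate in aqueous methanol then opens the chelate.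

Step 9
Reactants: 19 4-isopropoxybenzoic acid
Product: 20 4-isopropoxybenzoyl chloride
Conditions: (COCl)2, DMF (cat.), CH2Cl2, 0 °C → rt
Reagents that add atoms: oxalyl chloride, ClC(=O)C(Cl)=O
Why: Acid chloride formation through the chloroiminium species from oxalyl chloride and catalytic DMF is clean and leaves only gaseous by-products.

Step 10
Reactants: 18 6-[3-acetyl-4-ethoxy-2-hydroxy-6-(triisopropylsilyloxy)phenyl]-7-isopropoxy-5,4'-dimethoxyflavone; 20 4-isopropoxybenzoyl chloride
Product: 22 1-[6-ethoxy-2-hydroxy-3-(7-isopropoxy-5,4'-dimethoxyflavon-6-yl)-4-(triisopropylsilyloxy)phenyl]-3-(4-isopropoxyphenyl)propane-1,3-dione, via dilithium dianion 21 (not isolated)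
Conditions: LiN(SiMe3)2 (3.5 equiv), THF, −78 → −20 °C; then 20, −78 °C → rt; aq HCl work-up
Reagents that add atoms: none
Why: This is the Baker–Venkataraman aroyl transfer run in one pot as a Claisen acylation: the enolate carbon of the dianion takes the aroyl group (any O-aroyl ester formed first would migrate from O to C under the excess base), and the extra base absorbs the acidic diketone.

Step 11
Reactants: 22 the 1,3-diketone
Product: 23 5''-ethoxy-7,4'''-diisopropoxy-5,4'-dimethoxy-7''-(triisopropylsilyloxy)-6,8''-biflavone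
Conditions: p-TsOH·H2O (cat.), toluene, 80 °C
Reagents that add atoms: none
Why: Acid-catalysed cyclodehydration should close pyranone ring C of the apigenin half by 6-exo-trig attack of O8a'' on the aroyl carbonyl followed by loss of water, the standard end of a flavone synthesis from an o-hydroxyaryl 1,3-diketone.

Step 12
Reactants: 23 the silyl-protected biflavone
Product: 24 5''-ethoxy-7''-hydroxy-7,4'''-diisopropoxy-5,4'-dimethoxy-6,8''-biflavone
Conditions: Bu4NF, AcOH, THF, 0 °C
Reagents that add atoms: none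
Why: Fluoride cleaves the aryl O–Si bond selectively, and the acetic acid buffer keeps the liberated phenoxide from causing side reactions.

Step 13
Reactants: 24 5''-ethoxy-7''-hydroxy-7,4'''-diisopropoxy-5,4'-dimethoxy-6,8''-biflavone
Product: 25 5,7,5'',7'',4'''-pentahydroxy-4'-methoxy-6,8''-biflavone (CNP0302154.0)
Conditions: BCl3 (excess), CH2Cl2, −78 °C → rt; then H2O
Reagents that add atoms: none
Why: Lewis-acid ether cleavage with BCl3 should remove the two isopropyl ethers by an ionizing pathway and the 5-OMe and 5''-OEt groups through six-membered boron chelates with the neighbouring C4 and C4'' carbonyls, whereas the unchelated 4'-methyl ether has neither pathway open at or below room temperature.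

**Compound list**
1 | acacetin (5,7-dihydroxy-4'-methoxyflavone) | COc1ccc(cc1)-c1cc(=O)c2c(O)cc(O)cc2o1 | starting material
2 | 5-hydroxy-7-isopropoxy-4'-methoxyflavone | COc1ccc(cc1)-c1cc(=O)c2c(O)cc(OC(C)C)cc2o1 | intermediate
3 | 5-hydroxy-6-iodo-7-isopropoxy-4'-methoxyflavone | COc1ccc(cc1)-c1cc(=O)c2c(O)c(I)c(OC(C)C)cc2o1 | intermediate
4 | 6-iodo-7-isopropoxy-5,4'-dimethoxyflavone | COc1ccc(cc1)-c1cc(=O)c2c(OC)c(I)c(OC(C)C)cc2o1 | intermediate
5 | ethynyltrimethylsilane | C#C[Si](C)(C)C | starting material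
6 | 7-isopropoxy-5,4'-dimethoxy-6-[(trimethylsilyl)ethynyl]flavone | COc1ccc(cc1)-c1cc(=O)c2c(OC)c(C#C[Si](C)(C)C)c(OC(C)C)cc2o1 | intermediate
7 | 6-ethynyl-7-isopropoxy-5,4'-dimethoxyflavone | COc1ccc(cc1)-c1cc(=O)c2c(OC)c(C#C)c(OC(C)C)cc2o1 | intermediate
8 | lithium acetylide of 7 | COc1ccc(cc1)-c1cc(=O)c2c(OC)c(C#C[Li])c(OC(C)C)cc2o1 | intermediate (not isolated)
9 | lithium 2-(7-isopropoxy-5,4'-dimethoxyflavon-6-yl)ethynolate | COc1ccc(cc1)-c1cc(=O)c2c(OC)c(C#CO[Li])c(OC(C)C)cc2o1 | intermediate (not isolated)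
10 | 7-isopropoxy-5,4'-dimethoxy-6-[(triisopropylsilyloxy)ethynyl]flavone | COc1ccc(cc1)-c1cc(=O)c2c(OC)c(C#CO[Si](C(C)C)(C(C)C)C(C)C)c(OC(C)C)cc2o1 | intermediate
11 | 3-ethoxycyclobut-2-en-1-one | CCOC1=CC(=O)C1 | starting material
12 | (1-ethoxyvinyl)ketene (3-ethoxybuta-1,3-dien-1-one) | CCOC(=C)C=C=O | intermediate (not isolated)
13 | 4-(1-ethoxyvinyl)-2-(7-isopropoxy-5,4'-dimethoxyflavon-6-yl)-3-(triisopropylsilyloxy)cyclobut-2-en-1-one (racemic) | CCOC(=C)C1C(=O)C(=C1O[Si](C(C)C)(C(C)C)C(C)C)c1c(OC)c2c(cc1OC(C)C)oc(cc2=O)-c1ccc(OC)cc1 | intermediate (not isolated)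
14 | 5-ethoxy-2-(7-isopropoxy-5,4'-dimethoxyflavon-6-yl)-3-(triisopropylsilyloxy)hexa-1,3,5-trien-1-one (ketene carbon and ethoxyvinyl group cis) | CCOC(=C)/C=C(O[Si](C(C)C)(C(C)C)C(C)C)\C(=C=O)c1c(OC)c2c(cc1OC(C)C)oc(cc2=O)-c1ccc(OC)cc1 | intermediate (not isolated)
15 | 5-ethoxy-2-(7-isopropoxy-5,4'-dimethoxyflavon-6-yl)-3-(triisopropylsilyloxy)cyclohexa-2,4-dien-1-one | CCOC1=CC(O[Si](C(C)C)(C(C)C)C(C)C)=C(C(=O)C1)c1c(OC)c2c(cc1OC(C)C)oc(cc2=O)-c1ccc(OC)cc1 | intermediate (not isolated)
16 | 6-[4-ethoxy-2-hydroxy-6-(triisopropylsilyloxy)phenyl]-7-isopropoxy-5,4'-dimethoxyflavone (racemic axis) | COc1ccc(cc1)-c1cc(=O)c2c(OC)c(-c3c(O)cc(OCC)cc3O[Si](C(C)C)(C(C)C)C(C)C)c(OC(C)C)cc2o1 | intermediate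
17 | difluoroboron chelate of 18 (boron bridging O8a'' and the acetyl oxygen) | CC1=[O+][B-](F)(F)Oc2c(c(O[Si](C(C)C)(C(C)C)C(C)C)cc(OCC)c12)-c1c(OC)c2c(cc1OC(C)C)oc(cc2=O)-c1ccc(OC)cc1 | intermediate (not isolated)
18 | 6-[3-acetyl-4-ethoxy-2-hydroxy-6-(triisopropylsilyloxy)phenyl]-7-isopropoxy-5,4'-dimethoxyflavone | CC(=O)c1c(O)c(c(O[Si](C(C)C)(C(C)C)C(C)C)cc1OCC)-c1c(OC)c2c(cc1OC(C)C)oc(cc2=O)-c1ccc(OC)cc1 | intermediate
19 | 4-isopropoxybenzoic acid | CC(C)Oc1ccc(cc1)C(O)=O | starting material
20 | 4-isopropoxybenzoyl chloride | CC(C)Oc1ccc(cc1)C(Cl)=O | intermediate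
21 | dilithium enolate-phenoxide of 18 | C=C(O[Li])c1c(O[Li])c(c(O[Si](C(C)C)(C(C)C)C(C)C)cc1OCC)-c1c(OC)c2c(cc1OC(C)C)oc(cc2=O)-c1ccc(OC)cc1 | intermediate (not isolated)
22 | 1-[6-ethoxy-2-hydroxy-3-(7-isopropoxy-5,4'-dimethoxyflavon-6-yl)-4-(triisopropylsilyloxy)phenyl]-3-(4-isopropoxyphenyl)propane-1,3-dione | CC(C)Oc1ccc(cc1)C(=O)CC(=O)c1c(O)c(c(O[Si](C(C)C)(C(C)C)C(C)C)cc1OCC)-c1c(OC)c2c(cc1OC(C)C)oc(cc2=O)-c1ccc(OC)cc1 | intermediate
23 | 5''-ethoxy-7,4'''-diisopropoxy-5,4'-dimethoxy-7''-(triisopropylsilyloxy)-6,8''-biflavone | CC(C)Oc1ccc(cc1)-c1cc(=O)c2c(OCC)cc(O[Si](C(C)C)(C(C)C)C(C)C)c(c2o1)-c1c(OC)c2c(cc1OC(C)C)oc(cc2=O)-c1ccc(OC)cc1 | intermediate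
24 | 5''-ethoxy-7''-hydroxy-7,4'''-diisopropoxy-5,4'-dimethoxy-6,8''-biflavone | CC(C)Oc1ccc(cc1)-c1cc(=O)c2c(OCC)cc(O)c(c2o1)-c1c(OC)c2c(cc1OC(C)C)oc(cc2=O)-c1ccc(OC)cc1 | intermediate
25 | 5,7,5'',7'',4'''-pentahydroxy-4'-methoxy-6,8''-biflavone (CNP0302154.0, racemic axis) | COc1ccc(-c2cc(=O)c3c(O)c(-c4c(O)cc(O)c5c(=O)cc(-c6ccc(O)cc6)oc45)c(O)cc3o2)cc1 | target

**Totals**
Total step count: 13. Longest linear sequence: 12 steps (steps 1–8 and 10–13, from acacetin); step 9 is a one-step side branch.

**Steps most likely to fail**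

Step 7. The vinylogous-ester resonance of 11 may slow its ring opening so much that, at the temperature then required, the siloxyalkyne undergoes a silyl shift to a silylketene or the cyclobutenone is consumed by self-condensation before the hindered [2+2] takes place. The fallback sets out from 10 and comes back at 16, and makes ketene 12 by elimination instead of by ring opening. Saponification of commercial ethyl (E)-3-ethoxybut-2-enoate (KOH, aqueous EtOH) would give (E)-3-ethoxybut-2-enoic acid F1, and oxalyl chloride would convert it into (E)-3-ethoxybut-2-enoyl chloride F2. Slow addition of Et3N to F2 and 10 in toluene near room temperature should generate 12 by 1,4-dehydrochlorination and trap it as 13; warming to 80 °C would then carry 13 through 14 and 15 to 16.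

Step 8. The hydrogen fluoride released on chelate formation may strip the silyl ether, or acetylation may stray to C6''. The fallback sets out from 16 and comes back at 18, and uses symmetry instead of direction by a single phenol. Bu4NF would remove the silyl group to give 6-(4-ethoxy-2,6-dihydroxyphenyl)-7-isopropoxy-5,4'-dimethoxyflavone F3, whose two free ring positions are equivalent (enantiotopic). Acetylation with Ac2O and BF3·OEt2 can therefore give only 6-(3-acetyl-4-ethoxy-2,6-dihydroxyphenyl)-7-isopropoxy-5,4'-dimethoxyflavone F4. In F4 one OH is chelated to the acetyl group and the other, para to it, is free, so i-Pr3SiCl with imidazole in DMF should silylate only the latter and return 18.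

Step 6. The peroxide or the amide base may attack the pyranone, the ynolate may be silylated on carbon to a silylketene, or the siloxyalkyne may decompose on isolation. The fallback sets out from 4 and comes back at 18, and brings the oxygenated alkyne in as a preformed two-carbon unit. 2-(Trimethylsilyl)ethanol, KH and trichloroethylene would give (E)-1,2-dichlorovinyl 2-(trimethylsilyl)ethyl ether F5. Two equivalents of n-BuLi would convert F5 into lithium [2-(trimethylsilyl)ethoxy]ethynide F6, and ZnCl2 would give chlorozinc [2-(trimethylsilyl)ethoxy]ethynide F7. Negishi coupling of F7 with 4 (Pd(PPh3)4, THF) should give 7-isopropoxy-5,4'-dimethoxy-6-{[2-(trimethylsilyl)ethoxy]ethynyl}flavone F8. Benzannulation of F8 with 11 under the conditions of step 7 should give 6-{4-ethoxy-2-hydroxy-6-[2-(trimethylsilyl)ethoxy]phenyl}-7-isopropoxy-5,4'-dimethoxyflavone F9. CsF in DMF would remove the 2-(trimethylsilyl)ethyl group to give resorcinol F3, which is then taken through ketone F4 to 18 as described for step 8.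

**Further compounds**
F1 | step 7 | (E)-3-ethoxybut-2-enoic acid | CCO/C(C)=C/C(O)=O
F2 | step 7 | (E)-3-ethoxybut-2-enoyl chloride | CCO/C(C)=C/C(Cl)=O
F3 | step 8 | 6-(4-ethoxy-2,6-dihydroxyphenyl)-7-isopropoxy-5,4'-dimethoxyflavone | COc1ccc(cc1)-c1cc(=O)c2c(OC)c(-c3c(O)cc(OCC)cc3O)c(OC(C)C)cc2o1
F4 | step 8 | 6-(3-acetyl-4-ethoxy-2,6-dihydroxyphenyl)-7-isopropoxy-5,4'-dimethoxyflavone | CC(=O)c1c(O)c(c(O)cc1OCC)-c1c(OC)c2c(cc1OC(C)C)oc(cc2=O)-c1ccc(OC)cc1
F5 | step 6 | (E)-1,2-dichlorovinyl 2-(trimethylsilyl)ethyl ether | C[Si](C)(C)CCO/C(Cl)=C\Cl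
F6 | step 6 | lithium [2-(trimethylsilyl)ethoxy]ethynide | C[Si](C)(C)CCOC#C[Li]
F7 | step 6 | chlorozinc [2-(trimethylsilyl)ethoxy]ethynide | C[Si](C)(C)CCOC#C[Zn]Cl
F8 | step 6 | 7-isopropoxy-5,4'-dimethoxy-6-{[2-(trimethylsilyl)ethoxy]ethynyl}flavone | COc1ccc(cc1)-c1cc(=O)c2c(OC)c(C#COCC[Si](C)(C)C)c(OC(C)C)cc2o1
F9 | step 6 | 6-{4-ethoxy-2-hydroxy-6-[2-(trimethylsilyl)ethoxy]phenyl}-7-isopropoxy-5,4'-dimethoxyflavone | COc1ccc(cc1)-c1cc(=O)c2c(OC)c(-c3c(O)cc(OCC)cc3OCC[Si](C)(C)C)c(OC(C)C)cc2o1
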